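## The problem

Betaethrin E (28) is an achiral diaryl ether of two benzene rings. It has no stereocentre and no ring to close, so the task is one of substitution pattern, one crowded aryl–oxygen bond, and the order in which the oxygen functions are unmasked. Ring A is 1,2,3,5-tetrasubstituted: the ether oxygen on C1 lies between the palmitoyloxymethyl arm on C2 and a free hydroxyl on C6, and a methoxy group sits para to it on C4. Ring B is a methyl salicylate whose ester carbon C1′ lies between the aryloxy-bearing C2′ and the hydroxyl-bearing C6′, with a methyl group on C4′. The ether bond therefore joins a di-ortho-substituted phenol oxygen to a carbon ortho to a carboxyl group, a setting in which copper- or palladium-mediated etherification and SNAr are slow. Three phenolic oxygens must be told apart (one etherified, two free), and the benzylic alcohol must be the only site that is acylated. The groups that restrict the reagents are the primary benzylic palmitate, the methyl ester and the electron-rich ring A: the palmitate is lost on hydrogenolysis or to base and nucleophiles and would shift or be expelled next to a free ortho phenoxide, and ring A is easily oxidised once its phenol is free. The feature that opens a short route is on ring B: C2′ (O-aryl), C1′ (carboxyl carbon) and C6′ (oxygen) are contiguous, and without the carboxyl carbon ring B is symmetric orcinol. C1′ and C2′ can therefore be the two carbons of an aryne polarised by the oxygen on C6′, with C2′ taking the phenoxide and C1′ taking CO2.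

## Retrosynthesis

**Endgame.** The two free phenols of 28 are traced back to the methoxymethyl ethers of 27, the acyl C–O bond of the palmitate to alcohol 25 and hexadecanoyl chloride (26), and 25 to silyl ether 24. Acylation is placed after the ether bond because a palmitate ortho to a free phenoxide would migrate or leave, and before the phenols are freed because they would compete for the acid chloride. This order also keeps the waxy chain out of all earlier purifications. 24 differs from 28 only in protecting groups. The forward steps must remove a silyl ether beside two acetals and an ester, and then two acetals beside a benzylic ester, which calls for fluoride followed by dilute aqueous acid and rules out a final hydrogenolysis.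

**Key disconnection.** In 24 the C2′–O bond and the C1′–carboxyl bond are cut together, giving phenol 9, the ortho-silylaryl triflate 18 and carbon dioxide (19).
- Cutting the ether bond alone would require coupling the di-ortho-substituted 9 with a 2-halo-6-alkoxybenzoate, which itself needs a carboxyl placed between two oxygens.
- Cutting on the ring A side would require an electrophilic ring A carbon flanked by two substituents, which is worse.
- The double cut needs neither a metal catalyst nor a prefunctionalised benzoate: ring B shrinks to an orcinol derivative and both partners are simple arenes.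
- The forward reaction must do three things. Aryne 21 must accept phenoxide 20 at the carbon remote from its OMOM group. Arylpotassium 22 must survive until it is carboxylated to 23, which requires a medium free of proton donors. The benzylic silyl ether must resist fluoride, which is why it is a triisopropylsilyl ether.
- Methylation of 23 in the same flask gives 24.

**Ring B partner.** Triflate 18 is cut at its C–Si and S–O bonds to carbamate 16, then to carbamate 12, the mono-methoxymethyl ether 11 and orcinol (10). A halogen–metal exchange route would need a halogen between the two oxygens of 10, which direct halogenation does not deliver cleanly. Deprotonation between two cooperating oxygen directors puts silicon exactly there (via 13, 14 and 15). The forward steps require monoprotection of a symmetric diphenol, lithiation only between the oxygens, and a carbamate removal (via 17) mild enough to keep the aryl–silicon bond.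

**Ring A partner.** Phenol 9 is traced through benzyl ether 8, phenol 7, bromide 4, alcohol 3 and aldehyde 2 to the bromosalicylaldehyde 1. In 1 all four substituents of ring A already sit on the right carbons: bromine marks the future C6 oxygen and the formyl group the benzylic carbon. This avoids any regiochemical question that formylation or hydroxylation of a simpler methoxyphenol would raise. The C–Br bond becomes C–O by lithiation, borylation and oxidation (via 5 and 6), and the benzyl group keeps the C1 oxygen distinct from the C6 oxygen. The only demand beyond routine is that the final hydrogenolysis stop at the O-benzyl bond and spare the benzylic silyl ether.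

## Roads not taken

**Alternative 1:** Ring A would not be bought as an arene but built on a benzofuran-3-one that already contains ring B and the ether oxygen.
- Cut: through the C1–C2 and C5–C6 bonds of ring A.
- Forward key step: KOt-Bu would add keto ester A2 through its C2 enolate to the alkyne carbon of ynone A3 that bears the silyloxymethyl group. The methyl ketone enolate would then close the six-membered ring on the ester to give spiro dienone A1. Methoxide would later open the five-membered ring at its ketone, releasing ring A as a phenol and ring B as its methyl ester and erasing the spiro centre.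
- Merits: the crowded ether oxygen is never made by an intermolecular arylation, the methyl ester comes out of the ring opening, and two C–C bonds and a ring form in one flask.
- Weak points: the C4 oxygen must be methylated while the C6 oxygen stays free, yet in A1 these are the two ends of one vinylogous acid, so O-methylation has to choose between them. The ring opening must pick one of three carbonyl groups. A2 and A3 each need their own synthesis, and A2 requires acylation of an orcinol at the carbon between its oxygens.
- Comparison: on the ether bond this road is safer than the chosen one, which relies on an untested three-component coupling. Against that, the chosen plan fixes every ring A substituent in the purchased arene 1, leaves one selectivity question open (the direction of addition to aryne 21, where the substituent effect is well understood), and is shorter.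

**Alternative 2:** Ring A would again be built, this time by benzannulation.
- Cut: through the C2–C3 and C1–C6 bonds of ring A.
- Forward key step: chlorocyclobutenone A5 and the (Z)-vinylstannane A6, an enol ether that already carries ring B, would be joined by Stille coupling (Pd2(dba)3, tri(2-furyl)phosphine). Heating would open the four-membered ring to a dienylketene, whose 6π-electrocyclisation and tautomerisation give phenol A4.
- Merits: the regiochemistry of ring A follows from connectivity, the conditions are neutral, and A4 emerges with both phenols free, so the phenol protecting groups of the chosen route disappear. The aryl–oxygen bond problem is replaced by formation of an enol ether.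
- Weak points: A6 is a trisubstituted β-aryloxy vinylstannane of defined geometry with a free salicylate phenol, and its preparation is a project in itself. A5 is sensitive and must be made from a squaric acid derivative. Stoichiometric tin has to be removed, and ring B must still be prepared as a salicylate beforehand.
- Comparison: Alternative 2 is better in protecting-group economy and its key reaction type is established. The chosen plan is more convergent from purchasable arenes, avoids tin, and reaches the partners of its key step in far fewer steps.

**Alternative 3:** Here ring B would be the ring that is built.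
- Cut: through the C4′–C5′ and C1′–C6′ bonds of ring B.
- Forward key step: heating pyrone A8 with ketene acetal A9 would join pyrone C6 to the CH2 carbon and pyrone C3 to the acetal carbon (Diels–Alder reaction). Loss of CO2 and trimethylsilanol would give salicylate A7 with the ester and free phenol of ring B in place.
- Merits: the crowded ether bond is made beforehand as a vinylogous ester by addition–elimination on a 4-activated pyrone, which is easier than any arylation. The regiochemistry follows from the ester on pyrone C3, ring B needs no protecting group, and pyrone–ketene acetal benzannulation is an established reaction class.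
- Weak points: the 4-aryloxy group donates into the pyrone and lowers its reactivity as an electron-poor diene, so forcing temperatures are likely with the moisture-sensitive A9. The 3-carboxylated pyrone must be made and activated at C4 over several steps. The benzylic silyl ether and the MOM group must endure prolonged heating.
- Comparison: this road is ahead of the chosen plan in precedent for its key step, and it saves the ring B protecting group. Against that, the chosen plan takes ring B from orcinol in four steps, needs the same kind of ring A phenol (9) in any case, and delivers 24 from one flask, so the overall count is lower.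

Key step: step 11

Remark on the chemistry: 1, 10, 19, 26 and all reagents are taken as purchasable. 28 has no stereocentre, so no step has to control configuration. The benzylic alcohol is carried as a triisopropylsilyl ether, and the key step is run on a preformed potassium phenoxide in THF so that neither crown-activated fluoride nor a proton donor interferes.

## Route

Step 1
Reactants: 1 3-bromo-2-hydroxy-5-methoxybenzaldehyde
Product: 2 2-(benzyloxy)-3-bromo-5-methoxybenzaldehyde
Conditions: BnBr, K2CO3, DMF, rt
Reagents that add atoms: benzyl bromide, BrCc1ccccc1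
Why: Williamson ether synthesis on the phenoxide; the benzyl group masks the oxygen that will be the nucleophile of the key step, is inert to hydride and butyllithium, and is removable by hydrogenolysis.

Step 2
Reactants: 2 2-(benzyloxy)-3-bromo-5-methoxybenzaldehyde
Product: 3 [2-(benzyloxy)-3-bromo-5-methoxyphenyl]methanol
Conditions: NaBH4, MeOH/THF, 0 °C
Reagents that add atoms: none
Why: Hydride reduction of an aryl aldehyde to the primary benzylic alcohol; the aryl bromide and the ethers are untouched.

Step 3
Reactants: 3 [2-(benzyloxy)-3-bromo-5-methoxyphenyl]methanol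
Product: 4 {[2-(benzyloxy)-3-bromo-5-methoxyphenyl]methoxy}tri(propan-2-yl)silane
Conditions: TIPSCl, imidazole, DMF, rt
Reagents that add atoms: chlorotri(propan-2-yl)silane, CC(C)[Si](Cl)(C(C)C)C(C)C
Why: Imidazole-promoted silylation of a primary alcohol; the triisopropylsilyl ether is chosen because it must outlast butyllithium, hydrogenolysis and the fluoride of the key step.

Step 4
Reactants: 4 {[2-(benzyloxy)-3-bromo-5-methoxyphenyl]methoxy}tri(propan-2-yl)silane
Product: 7 2-(benzyloxy)-5-methoxy-3-({[tri(propan-2-yl)silyl]oxy}methyl)phenol, via aryllithium 5 (not isolated), via lithium aryltrimethoxyborate 6 (not isolated)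
Conditions: n-BuLi, THF, −78 °C; B(OMe)3, −78 °C to rt; then H2O2, aq. NaOH, 0 °C
Reagents that add atoms: hydrogen peroxide, OO
Why: Bromine–lithium exchange, borylation and oxidative aryl migration from boron to oxygen convert C–Br into C–OH at the carbon fixed by the starting material; exchange at −78 °C is faster than deprotonation of the benzyl ether.

Step 5
Reactants: 7 2-(benzyloxy)-5-methoxy-3-({[tri(propan-2-yl)silyl]oxy}methyl)phenol
Product: 8 {[2-(benzyloxy)-5-methoxy-3-(methoxymethoxy)phenyl]methoxy}tri(propan-2-yl)silane
Conditions: MOMCl, i-Pr2NEt, CH2Cl2, 0 °C to rt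
Reagents that add atoms: chloromethyl methyl ether, COCCl
Why: O-alkylation of the phenol to its methoxymethyl acetal, a group that is stable to hydrogenolysis, fluoride and base and is removed at the end together with the one on ring B.

Step 6
Reactants: 8 {[2-(benzyloxy)-5-methoxy-3-(methoxymethoxy)phenyl]methoxy}tri(propan-2-yl)silane
Product: 9 4-methoxy-2-(methoxymethoxy)-6-({[tri(propan-2-yl)silyl]oxy}methyl)phenol
Conditions: H2 (1 atm), Pd/C, EtOAc, rt
Reagents that add atoms: none
Why: Hydrogenolysis of the aryl benzyl ether; in an aprotic solvent the O-benzyl bond is cleaved much faster than the benzylic C–O bond of the silyl ether, and the acetal is inert. The electron-rich phenol is kept under inert gas.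

Step 7
Reactants: 10 orcinol (5-methylbenzene-1,3-diol)
Product: 11 3-(methoxymethoxy)-5-methylphenol
Conditions: NaH (1.0 equiv), MOMCl (1.0 equiv), DMF, 0 °C
Reagents that add atoms: chloromethyl methyl ether, COCCl
Why: Monoalkylation of a symmetric diphenol with one equivalent of base and electrophile; the outcome is statistical, the bis-ether and unreacted 10 are separated by chromatography, and 10 is recycled.

Step 8
Reactants: 11 3-(methoxymethoxy)-5-methylphenol
Product: 12 3-(methoxymethoxy)-5-methylphenyl N-(propan-2-yl)carbamate
Conditions: i-PrNCO, Et3N (cat.), CH2Cl2, rt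
Reagents that add atoms: 2-isocyanatopropane, CC(C)N=C=O
Why: Base-catalysed addition of the phenol to the isocyanate gives an N-monosubstituted carbamate, a strong ortho director that can later be removed under mild basic conditions.

Step 9
Reactants: 12 3-(methoxymethoxy)-5-methylphenyl N-(propan-2-yl)carbamate
Product: 16 3-(methoxymethoxy)-5-methyl-2-(trimethylsilyl)phenyl N-(propan-2-yl)carbamate, via N-silyl carbamate 13 (not isolated), via lithiated N-silyl carbamate 14 (not isolated), via doubly silylated carbamate 15 (not isolated)
Conditions: TBSOTf, TMEDA, Et2O, 0 °C to rt; n-BuLi, TMEDA, −78 °C; TMSCl, −78 °C to rt; aq. NH4Cl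
Reagents that add atoms: chlorotrimethylsilane, C[Si](C)(C)Cl
Why: Directed ortho-metalation: temporary N-silylation removes the acidic N–H, and the carbamate and OMOM groups jointly direct lithiation to the carbon between them. TMSCl traps the aryllithium at −78 °C before an anionic Fries shift can compete, and the N–Si bond hydrolyses on work-up.

Step 10
Reactants: 16 3-(methoxymethoxy)-5-methyl-2-(trimethylsilyl)phenyl N-(propan-2-yl)carbamate
Product: 18 3-(methoxymethoxy)-5-methyl-2-(trimethylsilyl)phenyl trifluoromethanesulfonate, via silylphenol 17 (not isolated)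
Conditions: Et2NH, DBU, MeCN, 40 °C; then PhNTf2, rt
Reagents that add atoms: 1,1,1-trifluoro-N-phenyl-N-(trifluoromethanesulfonyl)methanesulfonamide, O=S(=O)(N(c1ccccc1)S(=O)(=O)C(F)(F)F)C(F)(F)F
Why: E1cB cleavage of the N-monosubstituted carbamate (the isocyanate is scavenged by diethylamine as a urea) frees the phenoxide, which is triflated in the same flask; the purely basic conditions spare the aryl–silicon bond and the acetal.

Step 11
Reactants: 9 4-methoxy-2-(methoxymethoxy)-6-({[tri(propan-2-yl)silyl]oxy}methyl)phenol; 18 3-(methoxymethoxy)-5-methyl-2-(trimethylsilyl)phenyl trifluoromethanesulfonate; 19 carbon dioxide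
Product: 24 methyl 2-[4-methoxy-2-(methoxymethoxy)-6-({[tri(propan-2-yl)silyl]oxy}methyl)phenoxy]-6-(methoxymethoxy)-4-methylbenzoate, via potassium phenoxide 20 (not isolated), via aryne 21 (not isolated), via arylpotassium 22 (not isolated), via potassium benzoate 23 (not isolated)
Conditions: KH (1.0 equiv), THF, 0 °C; then 18 (1.5 equiv), KF, 18-crown-6, CO2 (1 atm), THF, 0 °C to rt; then MeI, DMF, rt
Reagents that add atoms: iodomethane, CI
Why: Proposed new method: KH converts 9 into potassium phenoxide 20 with hydrogen as the only by-product, so no proton donor remains in the THF; fluoride (KF solubilised by 18-crown-6) attacks the trimethylsilyl group of 18 and loss of triflate gives aryne 21. The OMOM group next to the triple bond distorts 21 so that the remote aryne carbon is the more linear and more electrophilic one; the hindered oxygen of 20 bonds there, which is also the less crowded terminus, and the resulting arylpotassium 22 lies between the OMOM and aryloxy oxygens, where it is inductively stabilised. 22 is captured by dissolved CO2 (the C–C bond) to give benzoate 23, and iodomethane esterifies 23 in the same flask by SN2 displacement, so the acid-labile acetals never meet a free ortho carboxylic acid. The closest known reaction types are the fluoride-triggered three-component coupling of ortho-silylaryl triflates with amines and CO2 to anthranilic acids, the two-component O-arylation of phenols by such arynes, and the regioselective addition of nucleophiles to 3-alkoxyarynes; the new element is a phenoxide as the nucleophile of the CO2-terminated coupling. No ring is closed and no stereocentre is formed. The step needs regioselectivity (oxygen at the remote carbon, carboxyl at the carbon between the two oxygens), secured by the inductive OMOM substituent and the bulk of the 2,6-disubstituted phenoxide, and it needs carboxylation to beat protonation, secured by the absence of acidic hydrogens (preformed phenoxide, THF, no hydrogencarbonate); the triisopropylsilyl ether is chosen to resist the fluoride.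

Step 12
Reactants: 24 methyl 2-[4-methoxy-2-(methoxymethoxy)-6-({[tri(propan-2-yl)silyl]oxy}methyl)phenoxy]-6-(methoxymethoxy)-4-methylbenzoate
Product: 25 methyl 2-[2-(hydroxymethyl)-4-methoxy-6-(methoxymethoxy)phenoxy]-6-(methoxymethoxy)-4-methylbenzoate
Conditions: TBAF, AcOH, THF, 0 °C to rt
Reagents that add atoms: none
Why: Fluoride cleavage of the silyl ether; acetic acid buffers the alkoxide, and the di-ortho-substituted benzoate is too hindered for lactonisation onto the new alcohol.

Step 13
Reactants: 25 methyl 2-[2-(hydroxymethyl)-4-methoxy-6-(methoxymethoxy)phenoxy]-6-(methoxymethoxy)-4-methylbenzoate; 26 hexadecanoyl chloride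
Product: 27 {5-methoxy-2-[2-(methoxycarbonyl)-3-(methoxymethoxy)-5-methylphenoxy]-3-(methoxymethoxy)phenyl}methyl hexadecanoate
Conditions: Et3N, DMAP (cat.), CH2Cl2, 0 °C to rt
Reagents that add atoms: none
Why: DMAP-catalysed acylation of the only free hydroxyl group in the molecule by the acid chloride.

Step 14
Reactants: 27 {5-methoxy-2-[2-(methoxycarbonyl)-3-(methoxymethoxy)-5-methylphenoxy]-3-(methoxymethoxy)phenyl}methyl hexadecanoate
Product: 28 Betaethrin E, methyl 2-[2-(hexadecanoyloxymethyl)-6-hydroxy-4-methoxyphenoxy]-6-hydroxy-4-methylbenzoate
Conditions: aq. HCl (2 M), THF, 40 °C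
Reagents that add atoms: none
Why: Acid-catalysed hydrolysis of the two aryl methoxymethyl acetals; dilute aqueous acid without an alcohol cosolvent cannot transesterify the palmitate or the methyl ester, and the benzylic C–O bond is not activated by a para or ortho hydroxyl group.

## Compound list

1 | 3-bromo-2-hydroxy-5-methoxybenzaldehyde | COc1cc(Br)c(O)c(C=O)c1 | starting material
2 | 2-(benzyloxy)-3-bromo-5-methoxybenzaldehyde | COc1cc(Br)c(OCc2ccccc2)c(C=O)c1 | intermediate
3 | [2-(benzyloxy)-3-bromo-5-methoxyphenyl]methanol | COc1cc(Br)c(OCc2ccccc2)c(CO)c1 | intermediate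
4 | {[2-(benzyloxy)-3-bromo-5-methoxyphenyl]methoxy}tri(propan-2-yl)silane | COc1cc(Br)c(OCc2ccccc2)c(CO[Si](C(C)C)(C(C)C)C(C)C)c1 | intermediate
5 | [2-(benzyloxy)-5-methoxy-3-({[tri(propan-2-yl)silyl]oxy}methyl)phenyl]lithium | COc1cc([Li])c(OCc2ccccc2)c(CO[Si](C(C)C)(C(C)C)C(C)C)c1 | intermediate (not isolated)
6 | lithium [2-(benzyloxy)-5-methoxy-3-({[tri(propan-2-yl)silyl]oxy}methyl)phenyl]trimethoxyborate | [Li+].COc1cc([B-](OC)(OC)OC)c(OCc2ccccc2)c(CO[Si](C(C)C)(C(C)C)C(C)C)c1 | intermediate (not isolated)
7 | 2-(benzyloxy)-5-methoxy-3-({[tri(propan-2-yl)silyl]oxy}methyl)phenol | COc1cc(O)c(OCc2ccccc2)c(CO[Si](C(C)C)(C(C)C)C(C)C)c1 | intermediate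
8 | {[2-(benzyloxy)-5-methoxy-3-(methoxymethoxy)phenyl]methoxy}tri(propan-2-yl)silane | COCOc1cc(OC)cc(CO[Si](C(C)C)(C(C)C)C(C)C)c1OCc1ccccc1 | intermediate
9 | 4-methoxy-2-(methoxymethoxy)-6-({[tri(propan-2-yl)silyl]oxy}methyl)phenol | COCOc1cc(OC)cc(CO[Si](C(C)C)(C(C)C)C(C)C)c1O | intermediate
10 | orcinol (5-methylbenzene-1,3-diol) | Cc1cc(O)cc(O)c1 | starting material
11 | 3-(methoxymethoxy)-5-methylphenol | Cc1cc(O)cc(OCOC)c1 | intermediate
12 | 3-(methoxymethoxy)-5-methylphenyl N-(propan-2-yl)carbamate | Cc1cc(OCOC)cc(OC(=O)NC(C)C)c1 | intermediate
13 | 3-(methoxymethoxy)-5-methylphenyl N-[tert-butyl(dimethyl)silyl]-N-(propan-2-yl)carbamate | Cc1cc(OCOC)cc(OC(=O)N(C(C)C)[Si](C)(C)C(C)(C)C)c1 | intermediate (not isolated)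
14 | [2-({[tert-butyl(dimethyl)silyl](propan-2-yl)carbamoyl}oxy)-6-(methoxymethoxy)-4-methylphenyl]lithium | Cc1cc(OCOC)c([Li])c(OC(=O)N(C(C)C)[Si](C)(C)C(C)(C)C)c1 | intermediate (not isolated)
15 | 3-(methoxymethoxy)-5-methyl-2-(trimethylsilyl)phenyl N-[tert-butyl(dimethyl)silyl]-N-(propan-2-yl)carbamate | Cc1cc(OCOC)c([Si](C)(C)C)c(OC(=O)N(C(C)C)[Si](C)(C)C(C)(C)C)c1 | intermediate (not isolated)
16 | 3-(methoxymethoxy)-5-methyl-2-(trimethylsilyl)phenyl N-(propan-2-yl)carbamate | Cc1cc(OCOC)c([Si](C)(C)C)c(OC(=O)NC(C)C)c1 | intermediate
17 | 3-(methoxymethoxy)-5-methyl-2-(trimethylsilyl)phenol (present in the flask as its DBU salt) | Cc1cc(OCOC)c([Si](C)(C)C)c(O)c1 | intermediate (not isolated)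
18 | 3-(methoxymethoxy)-5-methyl-2-(trimethylsilyl)phenyl trifluoromethanesulfonate | Cc1cc(OCOC)c([Si](C)(C)C)c(OS(=O)(=O)C(F)(F)F)c1 | intermediate
19 | carbon dioxide | O=C=O | starting material
20 | potassium 4-methoxy-2-(methoxymethoxy)-6-({[tri(propan-2-yl)silyl]oxy}methyl)phenoxide | [K+].COCOc1cc(OC)cc(CO[Si](C(C)C)(C(C)C)C(C)C)c1[O-] | intermediate (not isolated)
21 | 3-(methoxymethoxy)-5-methylbenzyne (triple bond between C1 and C2, OMOM on C3) | CC1=CC#CC(OCOC)=C1 | intermediate (not isolated)
22 | {2-[4-methoxy-2-(methoxymethoxy)-6-({[tri(propan-2-yl)silyl]oxy}methyl)phenoxy]-6-(methoxymethoxy)-4-methylphenyl}potassium | [K+].COCOc1cc(C)cc(Oc2c(CO[Si](C(C)C)(C(C)C)C(C)C)cc(OC)cc2OCOC)[c-]1 | intermediate (not isolated)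
23 | potassium 2-[4-methoxy-2-(methoxymethoxy)-6-({[tri(propan-2-yl)silyl]oxy}methyl)phenoxy]-6-(methoxymethoxy)-4-methylbenzoate | [K+].[O-]C(=O)c1c(OCOC)cc(C)cc1Oc1c(CO[Si](C(C)C)(C(C)C)C(C)C)cc(OC)cc1OCOC | intermediate (not isolated)
24 | methyl 2-[4-methoxy-2-(methoxymethoxy)-6-({[tri(propan-2-yl)silyl]oxy}methyl)phenoxy]-6-(methoxymethoxy)-4-methylbenzoate | COC(=O)c1c(OCOC)cc(C)cc1Oc1c(CO[Si](C(C)C)(C(C)C)C(C)C)cc(OC)cc1OCOC | intermediate
25 | methyl 2-[2-(hydroxymethyl)-4-methoxy-6-(methoxymethoxy)phenoxy]-6-(methoxymethoxy)-4-methylbenzoate | COC(=O)c1c(OCOC)cc(C)cc1Oc1c(CO)cc(OC)cc1OCOC | intermediate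
26 | hexadecanoyl chloride (palmitoyl chloride) | CCCCCCCCCCCCCCCC(Cl)=O | starting material
27 | {5-methoxy-2-[2-(methoxycarbonyl)-3-(methoxymethoxy)-5-methylphenoxy]-3-(methoxymethoxy)phenyl}methyl hexadecanoate | CCCCCCCCCCCCCCCC(=O)OCc1cc(OC)cc(OCOC)c1Oc1cc(C)cc(OCOC)c1C(=O)OC | intermediate
28 | Betaethrin E, methyl 2-[2-(hexadecanoyloxymethyl)-6-hydroxy-4-methoxyphenoxy]-6-hydroxy-4-methylbenzoate | CCCCCCCCCCCCCCCC(=O)OCc1cc(OC)cc(O)c1Oc1cc(C)cc(O)c1C(=O)OC | target

## Step count and risks

Total: 14 steps. Longest linear sequence: 10 steps (steps 1–6, then 11–14). The ring B branch (steps 7–10) is 4 steps and joins at step 11.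

**Step 11 (key step, proposed new method).**
- Most likely failure: protonation of arylpotassium 22 before it meets CO2 (adventitious water or slow gas uptake), which ends in the diaryl ether without the carboxyl group.
- Further risks: reversible carbonation of phenoxide 20 may lower the concentration of free nucleophile, so that aryne 21 is consumed by fluoride or by self-condensation. Attack of 20 at the sulfur of 18 (triflyl transfer) may consume both partners.
- Fallback (known chemistry), setting out from 9 and returning at 24: purchased 3-fluoro-5-methylphenol F1 is protected with MOMCl and i-Pr2NEt as 1-fluoro-3-(methoxymethoxy)-5-methylbenzene F2. Lithiation between fluorine and OMOM (n-BuLi, THF, −78 °C) gives [2-fluoro-6-(methoxymethoxy)-4-methylphenyl]lithium F3, which DMF formylates to 2-fluoro-6-(methoxymethoxy)-4-methylbenzaldehyde F4. Phenol 9 then displaces fluoride from F4 (Cs2CO3, DMF, 90 °C; SNAr activated by the ortho formyl group) to give 2-[4-methoxy-2-(methoxymethoxy)-6-({[tri(propan-2-yl)silyl]oxy}methyl)phenoxy]-6-(methoxymethoxy)-4-methylbenzaldehyde F5. Pinnick oxidation (NaClO2, NaH2PO4, 2-methylbut-2-ene, t-BuOH/H2O) gives 2-[4-methoxy-2-(methoxymethoxy)-6-({[tri(propan-2-yl)silyl]oxy}methyl)phenoxy]-6-(methoxymethoxy)-4-methylbenzoic acid F6, and MeI with K2CO3 in DMF returns 24.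

**Step 9.**
- Most likely failure: loss of the methoxymethyl group to the silyl triflate, incomplete N-silylation followed by isocyanate extrusion on lithiation, or anionic Fries migration of the carbamoyl group if the aryllithium warms before it is silylated.
- Fallback, setting out from 11 and returning at 18: 11 is carbamoylated with ClC(O)NEt2 and NaH in THF to 3-(methoxymethoxy)-5-methylphenyl N,N-diethylcarbamate F7, which needs no N-protection. s-BuLi and TMEDA in THF at −78 °C give [2-(diethylcarbamoyloxy)-6-(methoxymethoxy)-4-methylphenyl]lithium F8, and TMSCl gives 3-(methoxymethoxy)-5-methyl-2-(trimethylsilyl)phenyl N,N-diethylcarbamate F9. LiAlH4 in THF cleaves the carbamate to phenol 17 (isolated in this variant), and PhNTf2 with Et3N in CH2Cl2 gives 18.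

**Step 4.**
- Most likely failure: deprotonation of the O-benzyl methylene by the neighbouring aryllithium 5 with subsequent Wittig rearrangement, or protonation of 5, so that bromine is lost without oxygenation.
- Fallback, setting out from 4 and returning at 7: Miyaura borylation (B2pin2, PdCl2(dppf), KOAc, dioxane, 90 °C) gives 2-[2-(benzyloxy)-5-methoxy-3-({[tri(propan-2-yl)silyl]oxy}methyl)phenyl]-4,4,5,5-tetramethyl-1,3,2-dioxaborolane F10 without an organolithium, and NaBO3·4H2O in THF/H2O oxidises F10 to 7.

**Step 7.**
- Most likely failure: over-alkylation to the bis-ether alongside unreacted 10, because the two hydroxyl groups are equivalent; material is lost in a statistical mixture.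
- Fallback, replacing 10 as starting material and returning at 11: purchased 3-bromo-5-methylphenol F11 is protected with MOMCl and i-Pr2NEt as 1-bromo-3-(methoxymethoxy)-5-methylbenzene F12. Palladium-catalysed hydroxylation (Pd2(dba)3, t-BuXPhos, KOH, dioxane/H2O, 100 °C) converts F12 into 11 with no symmetry problem.

**Step 14.**
- Most likely failure: partial hydrolysis of the benzylic palmitate during acetal cleavage, or re-addition of the released formaldehyde to the electron-rich ring A.
- Fallback, setting out from 25 and returning at 28: both acetals are removed before acylation (aq. HCl, THF) to give methyl 2-[2-hydroxy-6-(hydroxymethyl)-4-methoxyphenoxy]-6-hydroxy-4-methylbenzoate F13. The primary alcohol of F13 is then acylated selectively in the presence of the two phenols by enzymatic transesterification (immobilised Candida antarctica lipase B, vinyl hexadecanoate, t-BuOMe, 40 °C), giving 28 without passing through 27.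

## Further compounds

F1 | step 11 | 3-fluoro-5-methylphenol | Cc1cc(O)cc(F)c1
F2 | step 11 | 1-fluoro-3-(methoxymethoxy)-5-methylbenzene | Cc1cc(F)cc(OCOC)c1
F3 | step 11 | [2-fluoro-6-(methoxymethoxy)-4-methylphenyl]lithium | Cc1cc(F)c([Li])c(OCOC)c1
F4 | step 11 | 2-fluoro-6-(methoxymethoxy)-4-methylbenzaldehyde | Cc1cc(F)c(C=O)c(OCOC)c1
F5 | step 11 | 2-[4-methoxy-2-(methoxymethoxy)-6-({[tri(propan-2-yl)silyl]oxy}methyl)phenoxy]-6-(methoxymethoxy)-4-methylbenzaldehyde | O=Cc1c(OCOC)cc(C)cc1Oc1c(CO[Si](C(C)C)(C(C)C)C(C)C)cc(OC)cc1OCOC
F6 | step 11 | 2-[4-methoxy-2-(methoxymethoxy)-6-({[tri(propan-2-yl)silyl]oxy}methyl)phenoxy]-6-(methoxymethoxy)-4-methylbenzoic acid | OC(=O)c1c(OCOC)cc(C)cc1Oc1c(CO[Si](C(C)C)(C(C)C)C(C)C)cc(OC)cc1OCOC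
F7 | step 9 | 3-(methoxymethoxy)-5-methylphenyl N,N-diethylcarbamate | CCN(CC)C(=O)Oc1cc(C)cc(OCOC)c1
F8 | step 9 | [2-(diethylcarbamoyloxy)-6-(methoxymethoxy)-4-methylphenyl]lithium | CCN(CC)C(=O)Oc1cc(C)cc(OCOC)c1[Li]
F9 | step 9 | 3-(methoxymethoxy)-5-methyl-2-(trimethylsilyl)phenyl N,N-diethylcarbamate | CCN(CC)C(=O)Oc1cc(C)cc(OCOC)c1[Si](C)(C)C
F10 | step 4 | 2-[2-(benzyloxy)-5-methoxy-3-({[tri(propan-2-yl)silyl]oxy}methyl)phenyl]-4,4,5,5-tetramethyl-1,3,2-dioxaborolane | COc1cc(B2OC(C)(C)C(C)(C)O2)c(OCc2ccccc2)c(CO[Si](C(C)C)(C(C)C)C(C)C)c1
F11 | step 7 | 3-bromo-5-methylphenol | Cc1cc(O)cc(Br)c1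
F12 | step 7 | 1-bromo-3-(methoxymethoxy)-5-methylbenzene | Cc1cc(Br)cc(OCOC)c1
F13 | step 14 | methyl 2-[2-hydroxy-6-(hydroxymethyl)-4-methoxyphenoxy]-6-hydroxy-4-methylbenzoate | COC(=O)c1c(O)cc(C)cc1Oc1c(CO)cc(OC)cc1O
A1 | alternative 1 | 6'-({[tert-butyl(dimethyl)silyl]oxy}methyl)-4,4'-dihydroxy-6-methyl-3H-spiro[1-benzofuran-2,1'-cyclohexa[3,5]diene]-2',3-dione (racemic) | Cc1cc(O)c2C(=O)C3(Oc2c1)C(=O)C=C(O)C=C3CO[Si](C)(C)C(C)(C)C
A2 | alternative 1 | methyl 4-hydroxy-6-methyl-3-oxo-2,3-dihydro-1-benzofuran-2-carboxylate (racemic) | COC(=O)C1Oc2cc(C)cc(O)c2C1=O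
A3 | alternative 1 | 5-{[tert-butyl(dimethyl)silyl]oxy}pent-3-yn-2-one | CC(=O)C#CCO[Si](C)(C)C(C)(C)C
A4 | alternative 2 | methyl 2-[2-({[tert-butyl(dimethyl)silyl]oxy}methyl)-6-hydroxy-4-methoxyphenoxy]-6-hydroxy-4-methylbenzoate | COC(=O)c1c(O)cc(C)cc1Oc1c(O)cc(OC)cc1CO[Si](C)(C)C(C)(C)C
A5 | alternative 2 | 4-chloro-3-methoxycyclobut-2-en-1-one (racemic) | COC1=CC(=O)C1Cl
A6 | alternative 2 | methyl 2-{[(Z)-3-{[tert-butyl(dimethyl)silyl]oxy}-2-(tributylstannyl)prop-1-en-1-yl]oxy}-6-hydroxy-4-methylbenzoate | COC(=O)c1c(O)cc(C)cc1O/C=C(/CO[Si](C)(C)C(C)(C)C)[Sn](CCCC)(CCCC)CCCC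
A7 | alternative 3 | methyl 2-[2-({[tert-butyl(dimethyl)silyl]oxy}methyl)-4-methoxy-6-(methoxymethoxy)phenoxy]-6-hydroxy-4-methylbenzoate | COC(=O)c1c(O)cc(C)cc1Oc1c(CO[Si](C)(C)C(C)(C)C)cc(OC)cc1OCOC
A8 | alternative 3 | methyl 4-[2-({[tert-butyl(dimethyl)silyl]oxy}methyl)-4-methoxy-6-(methoxymethoxy)phenoxy]-6-methyl-2-oxo-2H-pyran-3-carboxylate | COC(=O)C1=C(Oc2c(CO[Si](C)(C)C(C)(C)C)cc(OC)cc2OCOC)C=C(C)OC1=O
A9 | alternative 3 | 1,1-bis(trimethylsilyloxy)ethene | C=C(O[Si](C)(C)C)O[Si](C)(C)C
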